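The route disconnects ring C of the top gallocatechin unit across O1–C2 and C3–C4. Both bonds are made in one chiral-acid-catalysed inverse-demand oxa-Diels–Alder reaction between an o-quinone methide (O1=C8a–C4a=C4 of top ring A, with C4 already bonded to C8 of the middle unit) and an (E)-styrenyl pinacol boronate. The boron dictates the regiochemistry and is a masked 3-hydroxyl. The step exploits the all-equatorial 2,3-trans-3,4-trans (2,4-cis) pattern of ring C and the latent 1-oxadiene of the phloroglucinol ring A. The precursor is an o-hydroxybenzhydrol made from a lithiated, benzyl-protected gallocatechin-(4α→8)-catechin dimer and a salicylaldehyde.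

Key step: step 10

Remark: (+)-gallocatechin 3 is taken as purchasable; the C4 configuration of 6 and 7 and the carbinol configuration of 13 are of no consequence, because both centres are ionised in the following step.

Step 1
Reactants: 1 (+)-catechin
Product: 2 5,7,3′,4′-tetra-O-benzyl-(+)-catechin
Conditions: BnBr (4.4 equiv), K2CO3, DMF, 0 °C → rt
Reagents that add atoms: benzyl bromide, BrCc1ccccc1
Why: Williamson etherification in which carbonate deprotonates only the four phenols, so the secondary 3-OH stays free and no stereocentre is touched.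

Step 2
Reactants: 3 (+)-gallocatechin
Product: 4 5,7,3′,4′,5′-penta-O-benzyl-(+)-gallocatechin
Conditions: BnBr (5.5 equiv), K2CO3, DMF, argon, 0 °C → rt
Reagents that add atoms: benzyl bromide, BrCc1ccccc1
Why: Williamson etherification of the five phenols under exclusion of air, which should leave the aliphatic 3-OH and both stereocentres unchanged.

Step 3
Reactants: 4 penta-O-benzylgallocatechin
Product: 5 8-bromo-5,7,3′,4′,5′-penta-O-benzyl-(+)-gallocatechin
Conditions: NBS (1.0 equiv), CH2Cl2, −78 °C → rt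
Reagents that add atoms: N-bromosuccinimide, O=C1CCC(=O)N1Br
Why: electrophilic aromatic bromination at C8, the most nucleophilic position of a 5,7-dialkoxyflavan ring A; the bromine blocks C8 during the coupling and is the later handle for lithiation.

Step 4
Reactants: 5 8-bromo-penta-O-benzylgallocatechin
Product: 6 (2R,3S,4S)-8-bromo-4-(2-ethoxyethoxy)-5,7,3′,4′,5′-penta-O-benzylgallocatechin (4β, 3,4-cis)
Conditions: DDQ (2 equiv), 2-ethoxyethanol (5 equiv), CH2Cl2, rt
Reagents that add atoms: 2-ethoxyethanol, CCOCCO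
Why: DDQ benzylic oxidation, in which hydride abstraction from C4 gives a cation stabilised by ring A that the alcohol traps, so that only C4 is functionalised.

Step 5
Reactants: 6 4-(2-ethoxyethoxy) bromide
Product: 7 3-O-acetyl derivative of 6
Conditions: Ac2O, pyridine, DMAP (cat.), rt
Reagents that add atoms: acetic anhydride, CC(=O)OC(C)=O
Why: DMAP-catalysed acylation of the secondary 3-OH, which installs the participating group needed for the stereocontrol of step 6.

Step 6
Reactants: 7 3-O-acetyl-4-(2-ethoxyethoxy) bromide; 2 tetra-O-benzylcatechin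
Product: 8 3-O-acetyl-8-bromo-penta-O-benzylgallocatechin-(4α→8)-tetra-O-benzylcatechin
Conditions: 2 (3 equiv), TMSOTf (0.2 equiv), CH2Cl2, −78 °C
Reagents that add atoms: none
Why: Lewis-acid ionisation of the 4-alkoxy group followed by Friedel–Crafts-type attack of C8 of 2; the 3-acetoxy group bridges the C4 cation, so the arene enters anti to O3 and sets the 3,4-trans (4α) interflavan bond, while the C8 bromine prevents chain growth.

Step 7
Reactants: 9 2,4,6-trihydroxybenzaldehyde
Product: 10 4,6-bis(benzyloxy)-2-hydroxybenzaldehyde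
Conditions: BnBr (2.05 equiv), K2CO3, DMF, 0 °C → rt
Reagents that add atoms: benzyl bromide, BrCc1ccccc1
Why: Williamson etherification that should stop at the dibenzyl stage, because the last phenol is hydrogen-bonded to the formyl group and is the least nucleophilic.

Step 8
Reactants: 8 dimer bromide acetate; 10 4,6-bis(benzyloxy)-2-hydroxybenzaldehyde
Product: 13 dimer-derived o-hydroxybenzhydrol, via trilithiated dimer 11 (not isolated), via sodium formylphenoxide 12 (not isolated)
Conditions: 8, MeLi (3.3 equiv), THF, −78 °C; t-BuLi (2.1 equiv), −78 °C; then 12 (1.5 equiv, from 10 and NaH, THF, 0 °C), −78 → 0 °C; H2O; Et3N-deactivated SiO2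
Reagents that add atoms: none
Why: MeLi removes the hydroxyl proton and cleaves the acetate, t-BuLi effects bromine–lithium exchange at C8, and the aryllithium adds 1,2 to the formyl group of the pre-formed phenoxide; the carbinol centre forms as an epimer mixture that is planarised in step 10.

Step 9
Reactants: 14 3,4,5-tris(benzyloxy)benzaldehyde; 15 bis[(pinacolato)boryl]methane
Product: 17 (E)-2-[3,4,5-tris(benzyloxy)phenyl]ethenyl pinacol boronate, via lithiated diborylmethane 16 (not isolated)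
Conditions: 15, lithium 2,2,6,6-tetramethylpiperidide (LiTMP, 1.1 equiv), THF, 0 °C; then 14, −78 °C → rt
Reagents that add atoms: none
Why: boron–Wittig olefination, in which addition of the α-boryl carbanion to the aldehyde and syn elimination of the boron-bound alkoxide should give the E alkenyl boronate selectively.

Step 10
Reactants: 13 o-hydroxybenzhydrol; 17 (E)-alkenyl pinacol boronate
Product: 19 tetradeca-O-benzyl trimer carrying a pinacol boronate at C3 of the top unit (2,3-trans-3,4-trans), via o-quinone methide 18 (not isolated)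
Conditions: 17 (3 equiv), the appropriate enantiomer of 3,3′-bis(2,4,6-triisopropylphenyl)-1,1′-binaphthyl-2,2′-diyl N-triflylphosphoramide (10 mol %), 5 Å MS, toluene, −40 → 0 °C
Reagents that add atoms: none
Why: Proposed new method: the acid dehydrates 13 to the E-configured o-quinone methide 18 (1-oxadiene O1=C8a–C4a=C4, held as a hydrogen-bonded chiral ion pair), which should add 17 in an asynchronous inverse-electron-demand oxa-[4+2] cycloaddition in which C4 bonds to the boron-bearing carbon (the developing cation at C2 is benzylic, alkoxy-stabilised and β to boron) and O1 then closes on C2; the closest known reaction type is the chiral-Brønsted-acid-catalysed hetero-Diels–Alder reaction of 4-aryl o-quinone methides with styrenes, extended here to a β-boryl styrene that keeps its boron. Ring C is closed in a single six-membered [4+2] annulation, with C3–C4 formed ahead of O1–C2 (in the stepwise limit, a six-membered closure of the phenolic oxygen on the benzylic cation). The C2/C3 trans relationship is fixed by the E geometry of 17 through suprafacial addition; the 3,4-trans (2,4-cis) relationship by the endo orientation of the dienophile aryl group (boron exo) towards the E-methide, which is also the all-equatorial arrangement; and the absolute sense at C4, and with it at C2 and C3, by the chiral phosphoramide anion shielding one face of the methide, the catalyst being the enantiomer that delivers the drawn configuration of 19. The step needs regioselectivity (secured jointly by aryl and boron), retention of boron against alkenyl transfer (pinacol ester, non-nucleophilic counter-anion) and chemoselectivity against Friedel–Crafts attack of the methide on free C6 positions (excess 17, dilution, low temperature).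

Step 11
Reactants: 19 cycloadduct boronate
Product: 20 tetradeca-O-benzyl prodelphinidin C2 (three free 3-OH groups)
Conditions: NaBO3·4H2O (5 equiv), THF/H2O (1:1), 0 °C → rt
Reagents that add atoms: sodium perborate, [Na+].[Na+].O[B-]1(O)OO[B-](O)(O)OO1
Why: boronate oxidation by 1,2-migration of C3 from boron to oxygen in the peroxoborate, which proceeds with retention and so converts the C3–B bond into the 3-OH trans to both neighbouring aryl groups.

Step 12
Reactants: 20 tetradeca-O-benzyl prodelphinidin C2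
Product: 21 prodelphinidin C2 [gallocatechin-(4α→8)-gallocatechin-(4α→8)-catechin]
Conditions: H2 (1 atm), Pd(OH)2/C, THF/MeOH/H2O, rt
Reagents that add atoms: none
Why: catalytic hydrogenolysis of the fourteen benzyl ethers, under which the interflavan bonds, the ring C ethers and all stereocentres should be unaffected.

Compound list
1 | (+)-catechin, (2R,3S) | O[C@H]1Cc2c(O)cc(O)cc2O[C@@H]1c1ccc(O)c(O)c1 | starting material
2 | 5,7,3′,4′-tetra-O-benzyl-(+)-catechin | O[C@H]1Cc2c(OCc3ccccc3)cc(OCc3ccccc3)cc2O[C@@H]1c1ccc(OCc2ccccc2)c(OCc2ccccc2)c1 | intermediate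
3 | (+)-gallocatechin, (2R,3S) | O[C@H]1Cc2c(O)cc(O)cc2O[C@@H]1c1cc(O)c(O)c(O)c1 | starting material
4 | 5,7,3′,4′,5′-penta-O-benzyl-(+)-gallocatechin | O[C@H]1Cc2c(OCc3ccccc3)cc(OCc3ccccc3)cc2O[C@@H]1c1cc(OCc2ccccc2)c(OCc2ccccc2)c(OCc2ccccc2)c1 | intermediate
5 | 8-bromo-5,7,3′,4′,5′-penta-O-benzyl-(+)-gallocatechin | O[C@H]1Cc2c(OCc3ccccc3)cc(OCc3ccccc3)c(Br)c2O[C@@H]1c1cc(OCc2ccccc2)c(OCc2ccccc2)c(OCc2ccccc2)c1 | intermediate
6 | (2R,3S,4S)-8-bromo-4-(2-ethoxyethoxy)-penta-O-benzylgallocatechin (3,4-cis) | O[C@H]1[C@@H](OCCOCC)c2c(OCc3ccccc3)cc(OCc3ccccc3)c(Br)c2O[C@@H]1c1cc(OCc2ccccc2)c(OCc2ccccc2)c(OCc2ccccc2)c1 | intermediate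
7 | 3-O-acetyl-8-bromo-4-(2-ethoxyethoxy)-penta-O-benzylgallocatechin | CC(=O)O[C@H]1[C@@H](OCCOCC)c2c(OCc3ccccc3)cc(OCc3ccccc3)c(Br)c2O[C@@H]1c1cc(OCc2ccccc2)c(OCc2ccccc2)c(OCc2ccccc2)c1 | intermediate
8 | 3-O-acetyl-8-bromo-penta-O-benzylgallocatechin-(4α→8)-tetra-O-benzylcatechin | Brc1c(OCc3ccccc3)cc(OCc3ccccc3)c2c1O[C@H](c1cc(OCc3ccccc3)c(OCc3ccccc3)c(OCc3ccccc3)c1)[C@@H](OC(C)=O)[C@@H]2c1c(OCc3ccccc3)cc(OCc3ccccc3)c2c1O[C@H](c1ccc(OCc3ccccc3)c(OCc3ccccc3)c1)[C@@H](O)C2 | intermediate
9 | 2,4,6-trihydroxybenzaldehyde | O=Cc1c(O)cc(O)cc1O | starting material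
10 | 4,6-bis(benzyloxy)-2-hydroxybenzaldehyde | O=Cc1c(O)cc(OCc2ccccc2)cc1OCc1ccccc1 | intermediate
11 | trilithiated dimer: 8-lithio dimer as its bis(lithium alkoxide), formed in situ | [Li]c1c(OCc3ccccc3)cc(OCc3ccccc3)c2c1O[C@H](c1cc(OCc3ccccc3)c(OCc3ccccc3)c(OCc3ccccc3)c1)[C@@H](O[Li])[C@@H]2c1c(OCc3ccccc3)cc(OCc3ccccc3)c2c1O[C@H](c1ccc(OCc3ccccc3)c(OCc3ccccc3)c1)[C@@H](O[Li])C2 | intermediate
12 | sodium 3,5-bis(benzyloxy)-2-formylphenoxide, formed in situ | [Na+].[O-]c1cc(OCc2ccccc2)cc(OCc2ccccc2)c1C=O | intermediate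
13 | o-hydroxybenzhydrol: [4,6-bis(benzyloxy)-2-hydroxyphenyl](dimer-C8-yl)methanol, epimer mixture at the carbinol carbon | OC(c1c(O)cc(OCc3ccccc3)cc1OCc3ccccc3)c1c(OCc3ccccc3)cc(OCc3ccccc3)c2c1O[C@H](c1cc(OCc3ccccc3)c(OCc3ccccc3)c(OCc3ccccc3)c1)[C@@H](O)[C@@H]2c1c(OCc3ccccc3)cc(OCc3ccccc3)c2c1O[C@H](c1ccc(OCc3ccccc3)c(OCc3ccccc3)c1)[C@@H](O)C2 | intermediate
14 | 3,4,5-tris(benzyloxy)benzaldehyde | O=Cc1cc(OCc2ccccc2)c(OCc2ccccc2)c(OCc2ccccc2)c1 | starting material
15 | bis[(pinacolato)boryl]methane | CC1(C)OB(CB2OC(C)(C)C(C)(C)O2)OC1(C)C | starting material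
16 | lithiated bis[(pinacolato)boryl]methane, formed in situ | [Li]C(B1OC(C)(C)C(C)(C)O1)B1OC(C)(C)C(C)(C)O1 | intermediate
17 | (E)-2-[3,4,5-tris(benzyloxy)phenyl]ethenyl pinacol boronate | CC1(C)OB(/C=C/c2cc(OCc3ccccc3)c(OCc3ccccc3)c(OCc3ccccc3)c2)OC1(C)C | intermediate
18 | E-o-quinone methide of 13 (3,5-bis(benzyloxy)-6-arylmethylidene-cyclohexa-2,4-dienone), formed in situ | O=C4C=C(OCc3ccccc3)C=C(OCc3ccccc3)/C4=C\c1c(OCc3ccccc3)cc(OCc3ccccc3)c2c1O[C@H](c1cc(OCc3ccccc3)c(OCc3ccccc3)c(OCc3ccccc3)c1)[C@@H](O)[C@@H]2c1c(OCc3ccccc3)cc(OCc3ccccc3)c2c1O[C@H](c1ccc(OCc3ccccc3)c(OCc3ccccc3)c1)[C@@H](O)C2 | intermediate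
19 | tetradeca-O-benzyl trimer with a pinacol boronate in place of the top 3-OH (top ring C 2,3-trans-3,4-trans, boron in the spatial position of the later hydroxyl) | O(Cc3ccccc3)c1cc(OCc3ccccc3)c2c(c1)O[C@H](c1cc(OCc3ccccc3)c(OCc3ccccc3)c(OCc3ccccc3)c1)[C@@H](B4OC(C)(C)C(C)(C)O4)[C@@H]2c1c(OCc3ccccc3)cc(OCc3ccccc3)c2c1O[C@H](c1cc(OCc3ccccc3)c(OCc3ccccc3)c(OCc3ccccc3)c1)[C@@H](O)[C@@H]2c1c(OCc3ccccc3)cc(OCc3ccccc3)c2c1O[C@H](c1ccc(OCc3ccccc3)c(OCc3ccccc3)c1)[C@@H](O)C2 | intermediate
20 | tetradeca-O-benzyl prodelphinidin C2 | O(Cc3ccccc3)c1cc(OCc3ccccc3)c2c(c1)O[C@H](c1cc(OCc3ccccc3)c(OCc3ccccc3)c(OCc3ccccc3)c1)[C@@H](O)[C@@H]2c1c(OCc3ccccc3)cc(OCc3ccccc3)c2c1O[C@H](c1cc(OCc3ccccc3)c(OCc3ccccc3)c(OCc3ccccc3)c1)[C@@H](O)[C@@H]2c1c(OCc3ccccc3)cc(OCc3ccccc3)c2c1O[C@H](c1ccc(OCc3ccccc3)c(OCc3ccccc3)c1)[C@@H](O)C2 | intermediate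
21 | prodelphinidin C2, gallocatechin-(4α→8)-gallocatechin-(4α→8)-catechin | Oc1cc(O)c2c(c1)O[C@H](c1cc(O)c(O)c(O)c1)[C@@H](O)[C@@H]2c1c(O)cc(O)c2c1O[C@H](c1cc(O)c(O)c(O)c1)[C@@H](O)[C@@H]2c1c(O)cc(O)c2c1O[C@H](c1ccc(O)c(O)c1)[C@@H](O)C2 | target

Total step count: 12. Longest linear sequence: 9 steps (3 → 4 → 5 → 6 → 7 → 8 → 13 → 19 → 20 → 21, steps 2, 3, 4, 5, 6, 8, 10, 11, 12).

Steps most likely to fail

Step 10 (the step labelled as a proposed new method). What may go wrong: loss of boron by alkenyl transfer to C4 without closure of ring C; slow cycloaddition because the dienophile is only moderately nucleophilic, which lets the methide attack free C6 positions of another molecule; and poor facial selectivity if the catalyst and the chiral dimer are mismatched. The fallback sets out from 13 and comes back at 20. Aldehyde 14 would be homologated with dimethyl (1-diazo-2-oxopropyl)phosphonate (K2CO3, MeOH) to 5-ethynyl-1,2,3-tris(benzyloxy)benzene F1. F1 would be combined with 13 under Sc(OTf)3 catalysis (CH2Cl2, 0 °C) in the known o-quinone methide/aryl alkyne [4+2] annulation, which still closes ring C through O1–C2 and C3–C4 and should give the 2-aryl-4H-chromene (flav-2-ene) trimer F2; C4 epimers would be separated at this stage. Hydroboration of F2 with BH3·SMe2 (boron to C3 anti to the C4 aryl group, hydrogen syn at C2) and NaBO3 oxidation should then give 20 with the 2,3-trans-3,4-trans arrangement.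

Step 8. What may go wrong: incomplete bromine–lithium exchange or protonation of the hindered aryllithium, competing benzylic lithiation of benzyl ethers, and sluggish addition to the electron-rich phenoxide aldehyde. The fallback sets out from 10 and comes back at 13. Aldehyde 10 would be silylated (TBSCl, imidazole, DMF) to 4,6-bis(benzyloxy)-2-(tert-butyldimethylsilyloxy)benzaldehyde F3, a more electrophilic partner without a negative charge. Aryllithium 11, generated as in step 8, would add to F3 to give the silyl-protected carbinol F4 (a silyl shift to the benzylic oxygen would be inconsequential). TBAF (THF, 0 °C) would then liberate 13.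

Step 11. What may go wrong: β-elimination of the ring oxygen O1 from the boron ate complex, which opens ring C, competing with the 1,2-migration. The fallback sets out from 19 and comes back at 20. Boronate 19 would be converted with KHF2 (MeOH/H2O) into the potassium trifluoroborate F5, which would be oxidised within minutes by KHSO5 (as Oxone, acetone/H2O, rt) with retention at C3 and without a hydroxide-derived ate complex, giving 20.

Further compounds
F1 | step 10 | 5-ethynyl-1,2,3-tris(benzyloxy)benzene | C#Cc1cc(OCc2ccccc2)c(OCc2ccccc2)c(OCc2ccccc2)c1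
F2 | step 10 | tetradeca-O-benzyl trimer with a 2-aryl-4H-chromene (flav-2-ene) top unit | O(Cc3ccccc3)c1cc(OCc3ccccc3)c2c(c1)OC(c1cc(OCc3ccccc3)c(OCc3ccccc3)c(OCc3ccccc3)c1)=C[C@@H]2c1c(OCc3ccccc3)cc(OCc3ccccc3)c2c1O[C@H](c1cc(OCc3ccccc3)c(OCc3ccccc3)c(OCc3ccccc3)c1)[C@@H](O)[C@@H]2c1c(OCc3ccccc3)cc(OCc3ccccc3)c2c1O[C@H](c1ccc(OCc3ccccc3)c(OCc3ccccc3)c1)[C@@H](O)C2
F3 | step 8 | 4,6-bis(benzyloxy)-2-(tert-butyldimethylsilyloxy)benzaldehyde | O=Cc1c(O[Si](C)(C)C(C)(C)C)cc(OCc2ccccc2)cc1OCc1ccccc1
F4 | step 8 | O-silyl-protected benzhydrol (phenol as its tert-butyldimethylsilyl ether, epimer mixture at the carbinol carbon) | OC(c1c(O[Si](C)(C)C(C)(C)C)cc(OCc3ccccc3)cc1OCc3ccccc3)c1c(OCc3ccccc3)cc(OCc3ccccc3)c2c1O[C@H](c1cc(OCc3ccccc3)c(OCc3ccccc3)c(OCc3ccccc3)c1)[C@@H](O)[C@@H]2c1c(OCc3ccccc3)cc(OCc3ccccc3)c2c1O[C@H](c1ccc(OCc3ccccc3)c(OCc3ccccc3)c1)[C@@H](O)C2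
F5 | step 11 | potassium trifluoroborate corresponding to 19 | O(Cc3ccccc3)c1cc(OCc3ccccc3)c2c(c1)O[C@H](c1cc(OCc3ccccc3)c(OCc3ccccc3)c(OCc3ccccc3)c1)[C@@H]([B-](F)(F)F)[C@@H]2c1c(OCc3ccccc3)cc(OCc3ccccc3)c2c1O[C@H](c1cc(OCc3ccccc3)c(OCc3ccccc3)c(OCc3ccccc3)c1)[C@@H](O)[C@@H]2c1c(OCc3ccccc3)cc(OCc3ccccc3)c2c1O[C@H](c1ccc(OCc3ccccc3)c(OCc3ccccc3)c1)[C@@H](O)C2.[K+]
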